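Dividing ln(c(substrate) charged / c(substrate) found) by the time is an easy step, and for a curve that is not one exponential it replaces the curve by its mean. Amber and red carry the same acid as the flask, 0.162 mM, and the flask's charge of substrate lies between theirs, so I plan the flask from those two runs.

| flask | substrate | acid | remark | time |
|---|---|---|---|---|
| amber | 0.036 M | 0.162 mM | run made earlier |  |
| red | 0.081 M | 0.162 mM | run made earlier |  |
| green | 0.054 M | 0.081 mM | run made earlier |  |
| flask | 0.054 M | 0.162 mM |  | 80 min |

| run | time / min | substrate / % | target / % |
|---|---|---|---|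
| amber | 6.00 | 84.3 | 5.1 |
| amber | 20.0 | 59.3 | 15.3 |
| amber | 30.0 | 46.7 | 23.0 |
| amber | 50.0 | 31.0 | 31.7 |
| amber | 80.0 | 17.4 | 40.1 |
| amber | 90.0 | 15.0 | 40.9 |
| red | 6.00 | 74.3 | 6.0 |
| red | 20.0 | 44.1 | 16.0 |
| red | 30.0 | 32.0 | 19.7 |
| red | 50.0 | 19.3 | 24.8 |
| red | 80.0 | 11.0 | 31.3 |
| red | 90.0 | 7.8 | 32.1 |
| green | 8.00 | 76.2 | 4.6 |
| green | 25.0 | 48.8 | 14.0 |
| green | 40.0 | 35.6 | 17.8 |
| green | 60.0 | 23.8 | 23.0 |
| green | 90.0 | 14.1 | 28.5 |

(readings scatter by 0.5 percentage points)

- acid is the free proton; pH is minus the decimal logarithm of its molar concentration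
- percentages count the substrate that a species holds: one homo dimer counts as two
- steps that have been proposed: weak acid <-> conjugate base + acid; 2 substrate -> homo dimer; substrate + acid -> weak acid + acid + target; substrate -> weak acid + target; target -> over-reaction product

- part of the substrate that has reacted at 80 min
- pH of the solution at 80 min

My decision is whether to stop the flask at 80 min or leave it longer. At 80.0 min amber gives 0.0219 min⁻¹ and red gives 0.0276 min⁻¹, larger than amber's, which points to a second-order loss of substrate beside a first-order one. Interpolating linearly in the charge gives 0.0242 min⁻¹ for the flask, its mean pseudo-first-order loss constant at that reading time.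

The mean has a known error: amber at 30.0 min gives 0.0254 min⁻¹, higher than at 80.0 min. So a mean belongs to its reading time, and I interpolate between equal times. By this reckoning the flask keeps 14.5% of its substrate, so I expect 85.5% to have reacted. Between 80.0 min and 90.0 min amber lost 2.4 percentage points and red 3.2 points, so I stop at 80 min.

The forecast, reached by another route, gives 85.5% (83.5% to 87.5%) and pH 3.62 (3.5 to 3.74), starting from this: “The readings fit first-order formation of target plus a second-order dimer loss.”

    weak acid ⇌ conjugate base + acid, settled at all times (K = 1.30 × 10⁻⁶ M)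
    2 substrate → homo dimer (k = 17.0 M⁻¹ h⁻¹)
    substrate + acid → weak acid + acid + target (k = 3100 M⁻¹ h⁻¹)
    substrate → weak acid + target (k = 0.0950 h⁻¹)
    target → over-reaction product (k = 0.110 h⁻¹)

The flask gives 86.7% and pH 3.58, both inside the forecast's ranges, and its mean constant is 0.0252 min⁻¹, a little above my 0.0242 min⁻¹. The same flask read at 30 min takes the same reckoning from the amber and red readings at that time: my constant for it comes to 0.0304 min⁻¹, higher than 0.0242 min⁻¹, and by the reckoning leaves 40.2% of the substrate. That flask holds 39.2%.

(The numbers in the tables stem from a simulated flask for an exercise; the scatter is artificial.)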